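The 2,6,6-trimethylcyclohexene ring is built, not bought: ethyl 4-methyl-2-oxo-2H-pyran-3-carboxylate and isobutylene undergo an inverse-electron-demand Diels–Alder reaction and lose CO2, giving ethyl safranate. One operation forms the ring CH2–CH2 bond (isobutylene CH2 to pyrone C6) and the CMe2–C(sp2) bond and sets the tetrasubstituted ring alkene. It exploits the quaternary gem-dimethyl carbon of the carbocycle flanking that alkene: it steers regiochemistry and blocks aromatisation. The ester carbon becomes the first side-chain CH2; alkyne carboalumination gives an (E)-alkenyl iodide. The chroman stereocentre is set by palladium-catalysed asymmetric allylic etherification, and a Heck reaction joins both halves.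

Key step: step 2

Assumption (chemistry): the enantiomer of the ligand trans-N,N'-bis[2-(diphenylphosphino)benzoyl]cyclohexane-1,2-diamine is chosen to give the (2R)-chroman from the (E)-allyl carbonate in step 14.

Step 1
Reactants: 1 diethyl 2-(propan-2-ylidene)propanedioate
Product: 3 ethyl 4-methyl-2-oxo-2H-pyran-3-carboxylate, via dienamine diester 2 (not isolated)
Conditions: Me2NCH(OMe)2, DMF, 110 °C; then aq. HCl, AcOH, 70 °C
Reagents that add atoms: N,N-dimethylformamide dimethyl acetal COC(OC)N(C)C; water O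
Why: Vinylogous condensation of one allylic methyl group of the alkylidene malonate with the amide acetal gives push–pull dienamine 2, whose enamine is hydrolysed and lactonised onto the cis ester under acid (enamine condensation, then 6-exo lactonisation to the 2-pyranone), leaving the second methyl as the pyrone 4-methyl group.

Step 2
Reactants: 3 ethyl 4-methyl-2-oxo-2H-pyran-3-carboxylate; 4 2-methylprop-1-ene (isobutylene)
Product: 6 ethyl 2,6,6-trimethylcyclohexa-1,3-diene-1-carboxylate (ethyl safranate), via bridged lactone 5 (not isolated)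
Conditions: isobutylene (20 equiv), toluene, BHT (cat.), sealed steel autoclave, 170 °C
Reagents that add atoms: none
Why: Inverse-electron-demand [4+2] cycloaddition of the electron-poor pyrone diene (C3=C4–C5=C6) with isobutylene gives bridged lactone 5, which expels CO2 by retro-[4+2] at this temperature and leaves the 1,3-diene 6. The closest known reaction type is the thermal cycloaddition–decarboxylation of 2-pyrone carboxylates with unactivated alkenes. The carbocycle closes in a [4+2] mode by two sigma bonds: the isobutylene CH2 to pyrone C6 (the ring CH2–CH2 bond of the target) and the CMe2 carbon to the ester-bearing C3. No stereocentre remains, since both bridgeheads of racemic 5 become sp2 carbons on loss of CO2. The step needs regioselectivity, which the 3-ester secures by making C6 the electrophilic diene terminus, so that the nucleophilic CH2 of the alkene bonds there and the developing positive charge sits on the tertiary carbon. The quaternary CMe2 carbon carries no hydrogen, so 6 cannot aromatise, and its bulk shields the diene from a second cycloaddition.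

Step 3
Reactants: 6 ethyl 2,6,6-trimethylcyclohexa-1,3-diene-1-carboxylate
Product: 7 ethyl 2,6,6-trimethylcyclohex-1-ene-1-carboxylate
Conditions: H2 (4 bar), RhCl(PPh3)3 (5 mol %), benzene/EtOH, 25 °C
Reagents that add atoms: none
Why: RhCl(PPh3)3 adds H2 cis across the accessible cis-disubstituted C3=C4 bond only, because the tetrasubstituted ester-bearing C1=C2 bond does not bind to rhodium (chemoselective homogeneous hydrogenation).

Step 4
Reactants: 7 ethyl 2,6,6-trimethylcyclohex-1-ene-1-carboxylate
Product: 8 (2,6,6-trimethylcyclohex-1-en-1-yl)methanol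
Conditions: LiAlH4, Et2O, 0 °C to reflux
Reagents that add atoms: none
Why: Hydride reduction of the hindered, weakly conjugated ester proceeds 1,2 to the allylic alcohol (LiAlH4 ester reduction).

Step 5
Reactants: 8 (2,6,6-trimethylcyclohex-1-en-1-yl)methanol
Product: 9 2-(bromomethyl)-1,3,3-trimethylcyclohex-1-ene
Conditions: PBr3, pyridine (cat.), pentane, −10 °C; used crude
Reagents that add atoms: phosphorus tribromide BrP(Br)Br
Why: The primary allylic alcohol is brominated via its phosphite ester by direct substitution, allylic transposition being blocked at the tetrasubstituted alkene carbon (PBr3 bromination).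

Step 6
Reactants: 9 2-(bromomethyl)-1,3,3-trimethylcyclohex-1-ene
Product: 11 2-(but-3-yn-1-yl)-1,3,3-trimethylcyclohex-1-ene, via silyl alkyne 10 (not isolated)
Conditions: 1-(trimethylsilyl)propyne, n-BuLi, THF, −78 °C to rt; then K2CO3, MeOH, rt
Reagents that add atoms: 1-(trimethylsilyl)propyne C[Si](C)(C)C#CC
Why: The lithiated silylpropyne alkylates the primary allylic bromide at its propargylic carbon (SN2), the silyl group suppressing allene formation, and K2CO3/MeOH then cleaves the C–Si bond (propargylation, then protodesilylation).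

Step 7
Reactants: 11 2-(but-3-yn-1-yl)-1,3,3-trimethylcyclohex-1-ene
Product: 13 2-[(3E)-4-iodo-3-methylbut-3-en-1-yl]-1,3,3-trimethylcyclohex-1-ene, via alkenylalane 12 (not isolated)
Conditions: Me3Al, Cp2ZrCl2 (25 mol %), CH2Cl2, 0 °C to rt; then I2, THF, −30 °C
Reagents that add atoms: trimethylaluminium C[Al](C)C; iodine II
Why: Zirconium-catalysed syn-carboalumination (Negishi carboalumination) places methyl on the internal alkyne carbon and aluminium on the terminus, and iodinolysis with retention gives the (E)-alkenyl iodide, the tetrasubstituted ring alkene being inert.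

Step 8
Reactants: 14 4-[(tert-butyldimethylsilyl)oxy]phenol
Product: 15 4-[(tert-butyldimethylsilyl)oxy]-2-iodophenol
Conditions: I2 (1.0 equiv), morpholine, CH2Cl2, 0 °C
Reagents that add atoms: iodine II
Why: Amine-mediated electrophilic iodination occurs ortho to the free hydroxyl (para position blocked), which activates far more strongly than the silyl ether.

Step 9
Reactants: 15 4-[(tert-butyldimethylsilyl)oxy]-2-iodophenol; 16 but-3-en-2-ol (racemic)
Product: 17 4-{5-[(tert-butyldimethylsilyl)oxy]-2-hydroxyphenyl}butan-2-one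
Conditions: Pd(OAc)2 (3 mol %), n-Bu4NCl, NaHCO3, DMF, 45 °C
Reagents that add atoms: none
Why: Heck arylation of the allylic alcohol at its terminal carbon, β-hydride elimination toward the carbinol carbon and tautomerisation deliver the 4-arylbutan-2-one directly.

Step 10
Reactants: 17 4-{5-[(tert-butyldimethylsilyl)oxy]-2-hydroxyphenyl}butan-2-one
Product: 18 4-[(tert-butyldimethylsilyl)oxy]-2-(3-oxobutyl)phenyl 2,2-dimethylpropanoate
Conditions: t-BuCOCl, Et3N, DMAP (cat.), CH2Cl2, 0 °C
Reagents that add atoms: pivaloyl chloride CC(C)(C)C(Cl)=O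
Why: Acylation of the phenol as the hindered pivalate prevents phenoxide-mediated oxa-Michael closure and silyl migration in the next step.

Step 11
Reactants: 18 4-[(tert-butyldimethylsilyl)oxy]-2-(3-oxobutyl)phenyl 2,2-dimethylpropanoate
Product: 19 ethyl (2E)-5-{5-[(tert-butyldimethylsilyl)oxy]-2-[(2,2-dimethylpropanoyl)oxy]phenyl}-3-methylpent-2-enoate
Conditions: (EtO)2P(O)CH2CO2Et, NaH, THF, 0 to 50 °C; (E)-isomer separated by chromatography
Reagents that add atoms: triethyl phosphonoacetate CCOC(=O)CP(=O)(OCC)OCC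
Why: Horner–Wadsworth–Emmons olefination of the methyl ketone should give mainly the (E)-enoate (larger chain trans to the ester), and the minor (Z)-isomer is to be removed by chromatography.

Step 12
Reactants: 19 ethyl (2E)-5-{5-[(tert-butyldimethylsilyl)oxy]-2-[(2,2-dimethylpropanoyl)oxy]phenyl}-3-methylpent-2-enoate
Product: 20 4-[(tert-butyldimethylsilyl)oxy]-2-[(3E)-5-hydroxy-3-methylpent-3-en-1-yl]phenol
Conditions: i-Bu2AlH (6 equiv), CH2Cl2, −78 to 0 °C; aq. potassium sodium tartrate
Reagents that add atoms: none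
Why: i-Bu2AlH reduces the enoate 1,2 to the allylic alcohol and cleaves the aryl pivalate in the same operation, while the aryl silyl ether is untouched.

Step 13
Reactants: 20 4-[(tert-butyldimethylsilyl)oxy]-2-[(3E)-5-hydroxy-3-methylpent-3-en-1-yl]phenol
Product: 21 (2E)-5-{5-[(tert-butyldimethylsilyl)oxy]-2-hydroxyphenyl}-3-methylpent-2-en-1-yl methyl carbonate
Conditions: ClCO2Me (1.1 equiv), pyridine, CH2Cl2, −20 °C
Reagents that add atoms: methyl chloroformate COC(Cl)=O
Why: Under weak-base conditions the primary allylic alcohol is acylated much faster than the neutral, ortho-substituted phenol (chemoselective carbonate formation).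

Step 14
Reactants: 21 (2E)-5-{5-[(tert-butyldimethylsilyl)oxy]-2-hydroxyphenyl}-3-methylpent-2-en-1-yl methyl carbonate
Product: 22 tert-butyl{[(2R)-2-ethenyl-2-methyl-3,4-dihydro-2H-chromen-6-yl]oxy}dimethylsilane
Conditions: Pd2(dba)3·CHCl3 (2 mol %), trans-N,N'-bis[2-(diphenylphosphino)benzoyl]cyclohexane-1,2-diamine (6 mol %, using the enantiomer that gives (2R)-22), AcOH (1 equiv), CH2Cl2 (0.05 M), 25 °C
Reagents that add atoms: none
Why: Zerovalent palladium ionises the allylic carbonate to a π-allyl complex that the phenol attacks at the tertiary terminus in a 6-exo sense, and the chiral diphosphine discriminates the interconverting π-allyl diastereomers (AcOH speeds their equilibration), so the quaternary C2 is set by ligand control (asymmetric Tsuji–Trost allylic etherification).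

Step 15
Reactants: 22 tert-butyl{[(2R)-2-ethenyl-2-methyl-3,4-dihydro-2H-chromen-6-yl]oxy}dimethylsilane; 13 2-[(3E)-4-iodo-3-methylbut-3-en-1-yl]-1,3,3-trimethylcyclohex-1-ene
Product: 23 tert-butyldimethyl({(2R)-2-methyl-2-[(1E,3E)-4-methyl-6-(2,6,6-trimethylcyclohex-1-en-1-yl)hexa-1,3-dien-1-yl]-3,4-dihydro-2H-chromen-6-yl}oxy)silane
Conditions: Pd(OAc)2 (10 mol %), Ag2CO3, MeCN, 50 °C
Reagents that add atoms: none
Why: In this Heck reaction the alkenylpalladium species from 13 adds to the unsubstituted vinyl carbon of 22, and syn β-hydride elimination, possible only away from the quaternary carbon, gives the (E,E)-diene with retention of the iodide geometry, silver carbonate keeping the conditions mild and suppressing isomerisation.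

Step 16
Reactants: 23 tert-butyldimethyl({(2R)-2-methyl-2-[(1E,3E)-4-methyl-6-(2,6,6-trimethylcyclohex-1-en-1-yl)hexa-1,3-dien-1-yl]-3,4-dihydro-2H-chromen-6-yl}oxy)silane
Product: 24 (2R)-2-methyl-2-[(1E,3E)-4-methyl-6-(2,6,6-trimethylcyclohex-1-en-1-yl)hexa-1,3-dien-1-yl]-3,4-dihydro-2H-chromen-6-ol
Conditions: n-Bu4NF, THF, 0 °C
Reagents that add atoms: none
Why: Fluoride cleaves the aryl silyl ether selectively (Si–F bond formation), leaving the diene and the tertiary allylic ether untouched.

Compound list
1 | diethyl 2-(propan-2-ylidene)propanedioate | CCOC(=O)C(=C(C)C)C(=O)OCC | starting material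
2 | diethyl 2-[(3E)-4-(dimethylamino)but-3-en-2-ylidene]propanedioate | CCOC(=O)C(C(=O)OCC)=C(C)/C=C/N(C)C | intermediate
3 | ethyl 4-methyl-2-oxo-2H-pyran-3-carboxylate | CCOC(=O)C1=C(C)C=COC1=O | intermediate
4 | 2-methylprop-1-ene (isobutylene) | CC(C)=C | starting material
5 | ethyl 5,8,8-trimethyl-3-oxo-2-oxabicyclo[2.2.2]oct-5-ene-4-carboxylate (racemic) | CCOC(=O)C12C(=O)OC(C=C1C)CC2(C)C | intermediate
6 | ethyl 2,6,6-trimethylcyclohexa-1,3-diene-1-carboxylate | CCOC(=O)C1=C(C)C=CCC1(C)C | intermediate
7 | ethyl 2,6,6-trimethylcyclohex-1-ene-1-carboxylate | CCOC(=O)C1=C(C)CCCC1(C)C | intermediate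
8 | (2,6,6-trimethylcyclohex-1-en-1-yl)methanol | OCC1=C(C)CCCC1(C)C | intermediate
9 | 2-(bromomethyl)-1,3,3-trimethylcyclohex-1-ene | BrCC1=C(C)CCCC1(C)C | intermediate
10 | trimethyl[4-(2,6,6-trimethylcyclohex-1-en-1-yl)but-1-yn-1-yl]silane | C[Si](C)(C)C#CCCC1=C(C)CCCC1(C)C | intermediate
11 | 2-(but-3-yn-1-yl)-1,3,3-trimethylcyclohex-1-ene | C#CCCC1=C(C)CCCC1(C)C | intermediate
12 | dimethyl[(1E)-2-methyl-4-(2,6,6-trimethylcyclohex-1-en-1-yl)but-1-en-1-yl]alumane | C[Al](C)/C=C(\C)CCC1=C(C)CCCC1(C)C | intermediate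
13 | 2-[(3E)-4-iodo-3-methylbut-3-en-1-yl]-1,3,3-trimethylcyclohex-1-ene | I/C=C(\C)CCC1=C(C)CCCC1(C)C | intermediate
14 | 4-[(tert-butyldimethylsilyl)oxy]phenol | CC(C)(C)[Si](C)(C)Oc1ccc(O)cc1 | starting material
15 | 4-[(tert-butyldimethylsilyl)oxy]-2-iodophenol | CC(C)(C)[Si](C)(C)Oc1ccc(O)c(I)c1 | intermediate
16 | but-3-en-2-ol (racemic) | CC(O)C=C | starting material
17 | 4-{5-[(tert-butyldimethylsilyl)oxy]-2-hydroxyphenyl}butan-2-one | CC(=O)CCc1cc(O[Si](C)(C)C(C)(C)C)ccc1O | intermediate
18 | 4-[(tert-butyldimethylsilyl)oxy]-2-(3-oxobutyl)phenyl 2,2-dimethylpropanoate | CC(=O)CCc1cc(O[Si](C)(C)C(C)(C)C)ccc1OC(=O)C(C)(C)C | intermediate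
19 | ethyl (2E)-5-{5-[(tert-butyldimethylsilyl)oxy]-2-[(2,2-dimethylpropanoyl)oxy]phenyl}-3-methylpent-2-enoate | CCOC(=O)/C=C(\C)CCc1cc(O[Si](C)(C)C(C)(C)C)ccc1OC(=O)C(C)(C)C | intermediate
20 | 4-[(tert-butyldimethylsilyl)oxy]-2-[(3E)-5-hydroxy-3-methylpent-3-en-1-yl]phenol | OC/C=C(\C)CCc1cc(O[Si](C)(C)C(C)(C)C)ccc1O | intermediate
21 | (2E)-5-{5-[(tert-butyldimethylsilyl)oxy]-2-hydroxyphenyl}-3-methylpent-2-en-1-yl methyl carbonate | COC(=O)OC/C=C(\C)CCc1cc(O[Si](C)(C)C(C)(C)C)ccc1O | intermediate
22 | tert-butyl{[(2R)-2-ethenyl-2-methyl-3,4-dihydro-2H-chromen-6-yl]oxy}dimethylsilane | C=C[C@@]1(C)CCc2cc(O[Si](C)(C)C(C)(C)C)ccc2O1 | intermediate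
23 | tert-butyldimethyl({(2R)-2-methyl-2-[(1E,3E)-4-methyl-6-(2,6,6-trimethylcyclohex-1-en-1-yl)hexa-1,3-dien-1-yl]-3,4-dihydro-2H-chromen-6-yl}oxy)silane | CC1=C(CC/C(C)=C/C=C/[C@@]2(C)CCc3cc(O[Si](C)(C)C(C)(C)C)ccc3O2)C(C)(C)CCC1 | intermediate
24 | (2R)-2-methyl-2-[(1E,3E)-4-methyl-6-(2,6,6-trimethylcyclohex-1-en-1-yl)hexa-1,3-dien-1-yl]-3,4-dihydro-2H-chromen-6-ol | CC1=C(CC/C(C)=C/C=C/[C@@]2(C)CCc3cc(O)ccc3O2)C(C)(C)CCC1 | target

Total step count: 16. Longest linear sequence: 9 steps (steps 1–7, 15 and 16; the chroman branch, steps 8–14, 15 and 16, is of equal length).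

Steps most likely to fail

Step 2. The cycloaddition may stall because isobutylene is only weakly nucleophilic, or bond formation may begin at the wrong diene terminus because the bond between the CMe2 carbon and the ester-bearing carbon is congested; prolonged heating may then consume the pyrone. Fallback: the same two ring carbons are joined by ring-closing metathesis instead of by cycloaddition. It sets out from compound 1 and comes back to the route at compound 7. CuI-catalysed conjugate addition of vinylmagnesium bromide to 1 should give diethyl 2-(2-methylbut-3-en-2-yl)propanedioate F1. Krapcho dealkoxycarbonylation (LiCl, wet DMSO, 160 °C) gives ethyl 3,3-dimethylpent-4-enoate F2. Its lithium enolate (LiN(i-Pr)2, THF, −78 °C) is C-acylated with but-3-enoyl chloride to racemic ethyl 2-(2-methylbut-3-en-2-yl)-3-oxohex-5-enoate F3. The second-generation Grubbs catalyst (CH2Cl2, 40 °C) joins the two inner vinyl carbons and closes the ring to racemic ethyl 6,6-dimethyl-2-oxocyclohex-4-ene-1-carboxylate F4. Hydrogenation (H2, Pd/C, EtOAc) gives racemic ethyl 2,2-dimethyl-6-oxocyclohexane-1-carboxylate F5. NaH and PhNTf2 give the enol triflate ethyl 6,6-dimethyl-2-{[(trifluoromethyl)sulfonyl]oxy}cyclohex-1-ene-1-carboxylate F6, and Me2CuLi (Et2O, −20 °C) replaces the triflate by methyl to give 7.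

Step 15. β-Aryloxy elimination from the alkylpalladium intermediate (opening of the chroman), reversible ionisation of the tertiary allylic aryl ether by zerovalent palladium (erosion of the C2 configuration) or slow insertion next to the quaternary carbon may limit the coupling. Fallback: the diene is assembled by cross-coupling of two alkenyl partners instead of by a Heck reaction. It sets out from compound 22 (with alkenylalane 12 generated from 11 as in step 7, without the iodine quench) and comes back at compound 23. Ozonolysis of 22 (O3, CH2Cl2, −78 °C; then PPh3) gives (2R)-6-[(tert-butyldimethylsilyl)oxy]-2-methyl-3,4-dihydro-2H-chromene-2-carbaldehyde F7. Takai olefination (CrCl2, CHI3, THF, 0 °C) gives tert-butyl({(2R)-2-[(E)-2-iodoethenyl]-2-methyl-3,4-dihydro-2H-chromen-6-yl}oxy)dimethylsilane F8. Negishi-type coupling of F8 with 12 (Pd(PPh3)4, ZnCl2, THF, rt) gives 23 with both double-bond geometries defined by the partners.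

Step 14. Facial discrimination at the π-allyl stage may be insufficient, and intermolecular O-allylation may compete with ring closure. Fallback: the stereocentre is set by reagent-controlled epoxidation and stereospecific ring closure. It sets out from compound 20 and comes back at compound 22. Sharpless asymmetric epoxidation of 20 (Ti(Oi-Pr)4, L-(+)-diethyl tartrate, t-BuOOH, CH2Cl2, −20 °C) should give 4-[(tert-butyldimethylsilyl)oxy]-2-{2-[(2S,3S)-3-(hydroxymethyl)-2-methyloxiran-2-yl]ethyl}phenol F9. Camphorsulfonic acid (cat., CH2Cl2, 0 °C) promotes 6-exo attack of the phenol at the tertiary epoxide carbon with inversion, giving (1S)-1-{(2R)-6-[(tert-butyldimethylsilyl)oxy]-2-methyl-3,4-dihydro-2H-chromen-2-yl}ethane-1,2-diol F10. 1,1'-Thiocarbonyldiimidazole (THF, 60 °C) converts the diol into the cyclic thionocarbonate (4S)-4-{(2R)-6-[(tert-butyldimethylsilyl)oxy]-2-methyl-3,4-dihydro-2H-chromen-2-yl}-1,3-dioxolane-2-thione F11, and heating with P(OMe)3 (Corey–Winter olefination) gives 22.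

Further compounds
F1 | step 2 | diethyl 2-(2-methylbut-3-en-2-yl)propanedioate | CCOC(=O)C(C(=O)OCC)C(C)(C)C=C
F2 | step 2 | ethyl 3,3-dimethylpent-4-enoate | CCOC(=O)CC(C)(C)C=C
F3 | step 2 | ethyl 2-(2-methylbut-3-en-2-yl)-3-oxohex-5-enoate (racemic) | CCOC(=O)C(C(=O)CC=C)C(C)(C)C=C
F4 | step 2 | ethyl 6,6-dimethyl-2-oxocyclohex-4-ene-1-carboxylate (racemic) | CCOC(=O)C1C(=O)CC=CC1(C)C
F5 | step 2 | ethyl 2,2-dimethyl-6-oxocyclohexane-1-carboxylate (racemic) | CCOC(=O)C1C(=O)CCCC1(C)C
F6 | step 2 | ethyl 6,6-dimethyl-2-{[(trifluoromethyl)sulfonyl]oxy}cyclohex-1-ene-1-carboxylate | CCOC(=O)C1=C(OS(=O)(=O)C(F)(F)F)CCCC1(C)C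
F7 | step 15 | (2R)-6-[(tert-butyldimethylsilyl)oxy]-2-methyl-3,4-dihydro-2H-chromene-2-carbaldehyde | O=C[C@@]1(C)CCc2cc(O[Si](C)(C)C(C)(C)C)ccc2O1
F8 | step 15 | tert-butyl({(2R)-2-[(E)-2-iodoethenyl]-2-methyl-3,4-dihydro-2H-chromen-6-yl}oxy)dimethylsilane | I/C=C/[C@@]1(C)CCc2cc(O[Si](C)(C)C(C)(C)C)ccc2O1
F9 | step 14 | 4-[(tert-butyldimethylsilyl)oxy]-2-{2-[(2S,3S)-3-(hydroxymethyl)-2-methyloxiran-2-yl]ethyl}phenol | OC[C@@H]1O[C@@]1(C)CCc2cc(O[Si](C)(C)C(C)(C)C)ccc2O
F10 | step 14 | (1S)-1-{(2R)-6-[(tert-butyldimethylsilyl)oxy]-2-methyl-3,4-dihydro-2H-chromen-2-yl}ethane-1,2-diol | OC[C@H](O)[C@@]1(C)CCc2cc(O[Si](C)(C)C(C)(C)C)ccc2O1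
F11 | step 14 | (4S)-4-{(2R)-6-[(tert-butyldimethylsilyl)oxy]-2-methyl-3,4-dihydro-2H-chromen-2-yl}-1,3-dioxolane-2-thione | S=C1OC[C@H](O1)[C@@]2(C)CCc3cc(O[Si](C)(C)C(C)(C)C)ccc3O2
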